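Remark on the chemistry: locants follow the target oxolane throughout (O1, C2 to C5, C9 on C3, C7' on C4; ring A on C2, ring B on C7', ring C in the caffeoyl group). TBS stands for tert-butyldimethylsilyl. Lactol 12 is carried as a mixture of anomers, which converge in step 10.

## Analysis of the target

The target is a 2,3,4-trisubstituted oxolane of the furan-lignan type whose primary C9 hydroxyl is esterified with (E)-caffeic acid. C2 carries guaiacyl ring A, C3 carries the C9 methylene, C4 carries the C7' methylene to guaiacyl ring B, and C5 is an unsubstituted CH2 bonded to O1. The three contiguous stereocentres are 2R, 3S, 4S: ring A and the C9 arm are trans, the C9 and C7' arms are cis. Sensitive groups are the three phenols (the catechol of ring C oxidises easily), the cinnamate ester (base-labile, and its alkene would not survive CO/H2 with rhodium), and the C2–O1 bond. That bond is benzylic and para to an oxygen, so acid can ionise it, which epimerises C2 or lets ring B attack C2. The hard part is the cis relation at C3/C4 next to a trans relation at C2/C3 on a flexible five-membered ring, where facial preferences are small and equilibration does not help. The strategy rests on C5: it is the only ring carbon without a carbon substituent and it is bonded to O1. It can therefore be added as a one-carbon carbonyl unit to C4 of an acyclic C3=C4 alkene whose allylic C2 hydroxyl becomes O1. C3 and C4 then arise together from one syn addition to an alkene of defined geometry.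

## Retrosynthetic reasoning

**Ester and phenols.** Target 19 is traced back to the tetrasilyl ester 18 (four O–Si bonds) and this to alcohol 14 and acid 17 (C9–O acyl bond). The caffeoyl group comes last because its alkene and catechol are incompatible with the carbonylation and the Lewis acid used earlier. Silyl ethers on all four phenols allow one closing fluoride step. Acid 17 comes from caffeic acid 15 by silylation.

**C9 hydroxyl and C5 methylene.** Alcohol 14 comes from the fully silylated oxolane 13 by removing only the alkyl silyl ether. Oxolane 13 comes from lactol 12 by replacing the C5 hydroxyl with hydrogen. This places a carbonyl oxidation level at C5, which is what the key step delivers.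

**Key disconnection.** In lactol 12 the O1–C5 and C4–C5 bonds are cut, together with the C3–H bond. This leads through the open hydroxy aldehyde 11 to the Z-trisubstituted allylic alcohol 10. The cut is made here because C5 carries nothing but O1 and can be a formyl carbon. One operation then gives the last skeletal carbon, the ring and two stereocentres. The forward reaction has to add H to C3 and a formyl group to C4 on the alkene face that carries the C2 oxygen.

**C2–C3 bond.** Alcohol 10 is cut between C2 and C3 into alkenyl iodide 9 and aldehyde 2. This is convergent, sets C2 by catalyst control, and carries the Z geometry of 9 unchanged into 10.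

**Alkenyl iodide.** Iodide 9 comes from iodo alcohol 8 by silylation, 8 from stannane 7, and 7 from alkynol 6 by trans-hydrostannation directed by the free hydroxyl. This fixes both the position of the metal (next to C9) and the geometry (metal cis to the benzyl arm).

**Alkyne and ring B.** Alkynol 6 is cut at the C7'–C(sp) bond into benzylic bromide 4 and propargyl alcohol 5. Bromide 4 comes from alcohol 3, and 3 from aldehyde 2, which is made from vanillin 1. Aldehyde 2 thus serves both aryl halves.

## Alternatives that were turned down

**Alternative 1:** conjugate addition and aldol on a chiral butenolide.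
- Disconnection: the C4–C7' and C2–C3 bonds, both made on a lactone whose carbonyl carbon later becomes C9 and whose acetal carbon becomes C5.
- Forward key step: the 2-lithio derivative of dithiane A2 adds to the β carbon of menthyloxybutenolide A1 anti to the alkoxy group. The lactone enolate is trapped in the same flask by aldehyde 2, giving lactone A3; no ring of the target is closed. Desulfurisation with Raney Ni, hydride reduction of lactone and acetal, and acid closure of O1–C2 would lead to 14.
- For: every operation has close analogies in this compound class. The absolute configuration comes from a crystalline auxiliary. The trans lactone translates into the cis C9/C7' relation.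
- Against: auxiliary and dithiane are stoichiometric and discarded. The carbinol centre made in the aldol is not used, because O1–C2 closes through a benzylic cation at C2. That ionisation is the one that also epimerises C2 or lets ring B attack it. A1 must be made and its acetal epimers separated.
- Comparison: on precedent this alternative is stronger, and its length is similar. The chosen strategy offers a catalytic C–C bond formation whose only added atoms come from CO and H2, catalyst control of C2, and no cationic step at C2.

**Alternative 2:** asymmetric palladium trimethylenemethane cycloaddition.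
- Disconnection: C2–C3 and O1–C5 in a [3+2] cycloaddition to the aldehyde.
- Forward key step: Pd2(dba)3 (zerovalent palladium) with a chiral phosphoramidite ionises carbonate A4 to an ester-stabilised trimethylenemethane complex. Its carbanion carbon adds to aldehyde 2 and the alkoxide closes on the allyl terminus, giving oxolane A5 with a methylene group on C4. Hydroboration of that alkene, a B-alkyl Suzuki coupling to bring in ring B, and ester reduction would give 14.
- For: one catalytic enantioselective step makes the ring, C2 and C3. The ester carbon is already C9. The route is very short.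
- Against: aldehyde 2 is electron-rich and a weak acceptor for such dipoles. In A5 the C3 hydrogen is α to the ester and allylic, so migration of the double bond into conjugation would erase C3. C4 is made afterwards by addition to an exocyclic alkene on a nearly flat ring, where the C3 ester and the C2 aryl group shield opposite faces. The cis C9/C7' relation would therefore rest on a modest facial preference.
- Comparison: it is equally catalytic and shorter. The chosen strategy offers a cis C3/C4 relation locked by one syn addition, and a precursor that cannot lose C3 by enolisation.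

**Alternative 3:** trivalent titanium epoxide radical cyclisation.
- Disconnection: C3–C4, inside an ether that already holds O1–C2 and O1–C5.
- Forward key step: Cp2TiCl (trivalent titanium, from Cp2TiCl2 and Zn) opens the terminal epoxide of the epoxy cinnamyl ether A6 to a C3 radical with a titanium alkoxide on C9. The radical adds 5-exo-trig to the cinnamyl alkene, and the benzylic C7' radical is reduced and protonated. The product A7 is the same compound as 14.
- For: it reaches 14 directly with the C9 hydroxyl free, so step 11 would not be needed. The conditions are neutral and spare the benzylic ether. This radical chemistry is well known.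
- Against: titanium is used in excess. C2 must be set beforehand, in practice by a resolution that costs half the material. C3 and C4 follow from the preference of a 5-exo transition state, which places the C2 and C3 groups trans reliably but gives the cis C3/C4 relation only as the major of several isomers. The benzylic radical can also end as alkene or dimer.
- Comparison: in step count and precedent this alternative is stronger. The chosen strategy offers C3/C4 stereochemistry fixed by mechanism and a catalyst-set C2, at the price of an unproven key step.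

Key step: step 9

## Route

**Step 1**
Reactants: 1 vanillin
Product: 2 4-(TBS-oxy)-3-methoxybenzaldehyde
Conditions: TBSCl, imidazole, CH2Cl2, 0 °C to rt
Reagents that add atoms: tert-butyldimethylsilyl chloride, CC(C)(C)[Si](C)(C)Cl
Why: Standard phenol silylation; the aldehyde is untouched, and 2 is both the electrophile of step 8 and the source of ring B.

**Step 2**
Reactants: 2 4-(TBS-oxy)-3-methoxybenzaldehyde
Product: 3 [4-(TBS-oxy)-3-methoxyphenyl]methanol
Conditions: NaBH4, MeOH/THF, 0 °C
Reagents that add atoms: none
Why: Borohydride reduction of an aryl aldehyde; a short reaction at 0 °C should leave the aryl silyl ether intact.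

**Step 3**
Reactants: 3 [4-(TBS-oxy)-3-methoxyphenyl]methanol
Product: 4 tert-butyl[4-(bromomethyl)-2-methoxyphenoxy]dimethylsilane
Conditions: PBr3, Et2O, 0 °C; used at once without chromatography
Reagents that add atoms: phosphorus tribromide, BrP(Br)Br
Why: Conversion of a benzylic alcohol to the bromide through its phosphite ester; the electron-rich bromide is labile and is therefore made cold and used directly.

**Step 4**
Reactants: 5 propargyl alcohol; 4 tert-butyl[4-(bromomethyl)-2-methoxyphenoxy]dimethylsilane
Product: 6 4-[4-(TBS-oxy)-3-methoxyphenyl]but-2-yn-1-ol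
Conditions: 5, EtMgBr (2 equiv per 5), THF, 0 °C to rt; then CuCl (10 mol%), 4, 50 °C
Reagents that add atoms: none
Why: Copper-catalysed coupling of the bis-magnesium derivative of propargyl alcohol with a benzylic bromide forms the C7'–C(sp) bond; no hydroxyl protection is needed, and the free hydroxyl is required in step 5.

**Step 5**
Reactants: 6 4-[4-(TBS-oxy)-3-methoxyphenyl]but-2-yn-1-ol
Product: 7 (Z)-4-[4-(TBS-oxy)-3-methoxyphenyl]-2-(tributylstannyl)but-2-en-1-ol
Conditions: Bu3SnH (slow addition), [Cp*RuCl]4 (1.5 mol%), CH2Cl2, rt
Reagents that add atoms: tributyltin hydride, CCCC[SnH](CCCC)CCCC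
Why: Hydroxyl-directed trans-hydrostannation: a hydrogen bond from the propargylic hydroxyl to the chloride on divalent ruthenium steers tin to the alkyne carbon next to C9, and H and Sn add trans, so tin ends up cis to the benzyl arm.

**Step 6**
Reactants: 7 (Z)-alkenylstannane
Product: 8 (Z)-4-[4-(TBS-oxy)-3-methoxyphenyl]-2-iodobut-2-en-1-ol
Conditions: I2, CH2Cl2, 0 °C
Reagents that add atoms: iodine, II
Why: Iododestannylation of an alkenylstannane proceeds with retention of alkene geometry; the silyl-protected arene is not iodinated by I2 alone.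

**Step 7**
Reactants: 8 (Z)-iodo alcohol
Product: 9 (Z)-1-(TBS-oxy)-4-[4-(TBS-oxy)-3-methoxyphenyl]-2-iodobut-2-ene
Conditions: TBSCl, imidazole, CH2Cl2, 0 °C to rt
Reagents that add atoms: tert-butyldimethylsilyl chloride, CC(C)(C)[Si](C)(C)Cl
Why: Silylation of the primary allylic alcohol; with C9 masked, only the C2 hydroxyl made in step 8 can bind the directing group and close onto C5 in step 9.

**Step 8**
Reactants: 9 (Z)-alkenyl iodide; 2 4-(TBS-oxy)-3-methoxybenzaldehyde
Product: 10 (1S,2Z)-1,4-bis[4-(TBS-oxy)-3-methoxyphenyl]-2-[(TBS-oxy)methyl]but-2-en-1-ol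
Conditions: CrCl2 (10 mol%), chiral 2-(2-sulfonamidophenyl)oxazoline ligand (11 mol%), 1,8-bis(dimethylamino)naphthalene (11 mol%), NiCl2(2,9-dimethyl-1,10-phenanthroline) (2 mol%), Mn (2 equiv), Cp2ZrCl2 (1.2 equiv), LiCl, MeCN, rt
Reagents that add atoms: none
Why: Catalytic asymmetric Nozaki–Hiyama–Kishi coupling: nickel activates the C–I bond, the alkenyl group passes to ligand-bound chromium and adds to the aldehyde with retention of the Z geometry, while Cp2ZrCl2 frees the chromium alkoxide and Mn returns chromium to the divalent state. The ligand enantiomer is chosen for addition to the Re face of 2, which gives the S carbinol (this centre becomes C2 and is R in the target only because the priorities change).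

**Step 9**
Reactants: 10 Z-trisubstituted allylic alcohol
Product: 12 (3S,4S,5R)-3-[4-(TBS-oxy)-3-methoxybenzyl]-4-[(TBS-oxy)methyl]-5-[4-(TBS-oxy)-3-methoxyphenyl]oxolan-2-ol as anomeric mixture, via hydroxy aldehyde 11 (not isolated)
Conditions: Rh(acac)(CO)2 (5 mol%), Ph2POMe (25 mol%), 4 Å molecular sieves, CO/H2 1:1 (40 bar), THF, 60 °C
Reagents that add atoms: carbon monoxide, [C-]#[O+]
Why: Proposed new method: Ph2POMe exchanges its methoxy group for the C2 hydroxyl of 10 without acid (the carbinol is benzylic and allylic and would ionise with acid), and the catalyst-bound phosphinite ester holds a hydride of monovalent rhodium over the alkene face that carries the C2 oxygen, so hydride goes to C3 and rhodium to C4 through a six-membered chelate (Rh–P–O–C2–C3–C4), the alternative being a tertiary alkyl rhodium at C3 on the way to a quaternary carbon; CO insertion and hydrogenolysis give the C4–C5 aldehyde 11 and pass the phosphinite to the next molecule of 10. The closest known reaction types are the phosphorus-directed diastereoselective hydroformylation of 1,1-disubstituted allylic alcohols bearing an ortho-diphenylphosphinobenzoate group and the hydroformylation of homoallylic alcohols directed by catalytic, reversibly bound phosphinites; a Z-trisubstituted allylic alcohol has been used in neither. The oxolane ring closes by 5-exo-trig addition of the freed C2 hydroxyl (O1) to the C5 aldehyde. C3 is set relative to C2 by face selection: allylic 1,3-strain with the Z benzyl arm keeps the C2–H bond in the alkene plane, ring A and the oxygen point to opposite faces, and delivery from the oxygen face puts the new C3–H cis to ring A, so ring A and the C9 arm are trans. This is the opposite sense to the known 1,1-disubstituted cases, where no Z substituent is present and the C2–H bond eclipses the C3 substituent instead. C4 is set relative to C3 by the suprafacial addition of H and Rh and the retentive CO insertion, which on the Z alkene places the C9 and C7' arms cis. The step needs regioselectivity for C4 over C3 and C7', face selectivity, and hydroformylation in preference to hydrogenation; the substitution pattern, the tether and the Z geometry secure the first two, and CO pressure at moderate temperature should secure the third.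

**Step 10**
Reactants: 12 lactol (both anomers)
Product: 13 (2R,3S,4S)-2-[4-(TBS-oxy)-3-methoxyphenyl]-4-[4-(TBS-oxy)-3-methoxybenzyl]-3-[(TBS-oxy)methyl]oxolane
Conditions: Et3SiH (3 equiv), BF3·OEt2 (2 equiv), CH2Cl2, −78 °C; cold quench with Et3N then aq. NaHCO3
Reagents that add atoms: none
Why: Ionic lactol reduction: the Lewis acid gives the cyclic oxocarbenium ion at C5, which the silane reduces; C5 becomes CH2, so both anomers converge, and at −78 °C the benzylic C2–O1 bond should not ionise.

**Step 11**
Reactants: 13 trisilyl oxolane
Product: 14 [(2R,3S,4S)-2-[4-(TBS-oxy)-3-methoxyphenyl]-4-[4-(TBS-oxy)-3-methoxybenzyl]oxolan-3-yl]methanol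
Conditions: camphorsulfonic acid (0.1 equiv), MeOH/CH2Cl2 1:1, 0 °C
Reagents that add atoms: none
Why: Acid-catalysed methanolysis removes the primary alkyl silyl ether much faster than the aryl silyl ethers, whose oxygen is less basic, so only the C9 hydroxyl is freed.

**Step 12**
Reactants: 15 caffeic acid
Product: 17 (E)-3-[3,4-bis(TBS-oxy)phenyl]prop-2-enoic acid, via silyl ester 16 (not isolated)
Conditions: TBSCl (3.5 equiv), imidazole, DMF, rt; then AcOH/THF/H2O, rt
Reagents that add atoms: tert-butyldimethylsilyl chloride, CC(C)(C)[Si](C)(C)Cl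
Why: Exhaustive silylation followed by hydrolysis of the far more labile silyl ester leaves the two aryl silyl ethers; the masked catechol cannot be acylated or oxidised in steps 13 and 14.

**Step 13**
Reactants: 14 primary alcohol; 17 bis-silyl caffeic acid
Product: 18 [(2R,3S,4S)-2-[4-(TBS-oxy)-3-methoxyphenyl]-4-[4-(TBS-oxy)-3-methoxybenzyl]oxolan-3-yl]methyl (E)-3-[3,4-bis(TBS-oxy)phenyl]prop-2-enoate
Conditions: EDC·HCl, DMAP (0.3 equiv), CH2Cl2, 0 °C to rt
Reagents that add atoms: none
Why: Steglich esterification of a primary alcohol; the neutral conditions do not touch the silyl ethers, the E alkene or the benzylic C2–O1 ether.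

**Step 14**
Reactants: 18 tetrasilyl ester
Product: 19 [(2R,3S,4S)-2-(4-hydroxy-3-methoxyphenyl)-4-(4-hydroxy-3-methoxybenzyl)oxolan-3-yl]methyl (E)-3-(3,4-dihydroxyphenyl)prop-2-enoate
Conditions: Bu4NF (4.5 equiv), AcOH (5 equiv), THF, 0 °C, under argon
Reagents that add atoms: none
Why: Fluoride cleaves the four aryl silyl ethers quickly; buffering with acetic acid keeps the phenoxides protonated, so the cinnamate ester should not be cleaved and the catechol should not be oxidised.

## Compound list

1 | vanillin | COc1cc(C=O)ccc1O | starting material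
2 | 4-(TBS-oxy)-3-methoxybenzaldehyde | COc1cc(C=O)ccc1O[Si](C)(C)C(C)(C)C | intermediate
3 | [4-(TBS-oxy)-3-methoxyphenyl]methanol | COc1cc(CO)ccc1O[Si](C)(C)C(C)(C)C | intermediate
4 | tert-butyl[4-(bromomethyl)-2-methoxyphenoxy]dimethylsilane | COc1cc(CBr)ccc1O[Si](C)(C)C(C)(C)C | intermediate
5 | propargyl alcohol | C#CCO | starting material
6 | 4-[4-(TBS-oxy)-3-methoxyphenyl]but-2-yn-1-ol | COc1cc(CC#CCO)ccc1O[Si](C)(C)C(C)(C)C | intermediate
7 | (Z)-4-[4-(TBS-oxy)-3-methoxyphenyl]-2-(tributylstannyl)but-2-en-1-ol | OC/C([Sn](CCCC)(CCCC)CCCC)=C/Cc1ccc(O[Si](C)(C)C(C)(C)C)c(OC)c1 | intermediate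
8 | (Z)-4-[4-(TBS-oxy)-3-methoxyphenyl]-2-iodobut-2-en-1-ol | OC/C(I)=C/Cc1ccc(O[Si](C)(C)C(C)(C)C)c(OC)c1 | intermediate
9 | (Z)-1-(TBS-oxy)-4-[4-(TBS-oxy)-3-methoxyphenyl]-2-iodobut-2-ene | CC(C)(C)[Si](C)(C)OC/C(I)=C/Cc1ccc(O[Si](C)(C)C(C)(C)C)c(OC)c1 | intermediate
10 | (1S,2Z)-1,4-bis[4-(TBS-oxy)-3-methoxyphenyl]-2-[(TBS-oxy)methyl]but-2-en-1-ol | O[C@@H](c1ccc(O[Si](C)(C)C(C)(C)C)c(OC)c1)/C(CO[Si](C)(C)C(C)(C)C)=C\Cc1ccc(O[Si](C)(C)C(C)(C)C)c(OC)c1 | intermediate
11 | (2S,3S,4R)-2-[4-(TBS-oxy)-3-methoxybenzyl]-3-[(TBS-oxy)methyl]-4-hydroxy-4-[4-(TBS-oxy)-3-methoxyphenyl]butanal | O=C[C@@H](Cc1ccc(O[Si](C)(C)C(C)(C)C)c(OC)c1)[C@@H](CO[Si](C)(C)C(C)(C)C)[C@@H](O)c1ccc(O[Si](C)(C)C(C)(C)C)c(OC)c1 | intermediate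
12 | (3S,4S,5R)-3-[4-(TBS-oxy)-3-methoxybenzyl]-4-[(TBS-oxy)methyl]-5-[4-(TBS-oxy)-3-methoxyphenyl]oxolan-2-ol, both anomers | COc1cc(C[C@@H]2C(O)O[C@@H](c3ccc(O[Si](C)(C)C(C)(C)C)c(OC)c3)[C@@H]2CO[Si](C)(C)C(C)(C)C)ccc1O[Si](C)(C)C(C)(C)C | intermediate
13 | (2R,3S,4S)-2-[4-(TBS-oxy)-3-methoxyphenyl]-4-[4-(TBS-oxy)-3-methoxybenzyl]-3-[(TBS-oxy)methyl]oxolane | COc1cc(C[C@@H]2CO[C@@H](c3ccc(O[Si](C)(C)C(C)(C)C)c(OC)c3)[C@@H]2CO[Si](C)(C)C(C)(C)C)ccc1O[Si](C)(C)C(C)(C)C | intermediate
14 | [(2R,3S,4S)-2-[4-(TBS-oxy)-3-methoxyphenyl]-4-[4-(TBS-oxy)-3-methoxybenzyl]oxolan-3-yl]methanol | COc1cc(C[C@@H]2CO[C@@H](c3ccc(O[Si](C)(C)C(C)(C)C)c(OC)c3)[C@@H]2CO)ccc1O[Si](C)(C)C(C)(C)C | intermediate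
15 | caffeic acid | O=C(O)/C=C/c1ccc(O)c(O)c1 | starting material
16 | TBS (E)-3-[3,4-bis(TBS-oxy)phenyl]prop-2-enoate | CC(C)(C)[Si](C)(C)OC(=O)/C=C/c1ccc(O[Si](C)(C)C(C)(C)C)c(O[Si](C)(C)C(C)(C)C)c1 | intermediate
17 | (E)-3-[3,4-bis(TBS-oxy)phenyl]prop-2-enoic acid | O=C(O)/C=C/c1ccc(O[Si](C)(C)C(C)(C)C)c(O[Si](C)(C)C(C)(C)C)c1 | intermediate
18 | [(2R,3S,4S)-2-[4-(TBS-oxy)-3-methoxyphenyl]-4-[4-(TBS-oxy)-3-methoxybenzyl]oxolan-3-yl]methyl (E)-3-[3,4-bis(TBS-oxy)phenyl]prop-2-enoate | COc1cc(C[C@@H]2CO[C@@H](c3ccc(O[Si](C)(C)C(C)(C)C)c(OC)c3)[C@@H]2COC(=O)/C=C/c2ccc(O[Si](C)(C)C(C)(C)C)c(O[Si](C)(C)C(C)(C)C)c2)ccc1O[Si](C)(C)C(C)(C)C | intermediate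
19 | [(2R,3S,4S)-2-(4-hydroxy-3-methoxyphenyl)-4-(4-hydroxy-3-methoxybenzyl)oxolan-3-yl]methyl (E)-3-(3,4-dihydroxyphenyl)prop-2-enoate | COc1cc(C[C@@H]2CO[C@@H](c3ccc(O)c(OC)c3)[C@@H]2COC(=O)/C=C/c2ccc(O)c(O)c2)ccc1O | target

## Step count and least certain steps

Total: 14 steps. Longest linear sequence: 13 steps (steps 1 to 11, then 13 and 14, from vanillin); step 12 is a one-step side branch.

**Step 9 (key step).**
- Likely failure: slow turnover on a trisubstituted alkene. The allylic phosphinite may be lost by a [2,3]-sigmatropic shift to a phosphine oxide. The double bond may migrate toward ring B by β-hydride elimination at C7' before CO inserts. Face selection may be incomplete if the conformer fixed by allylic strain is not the only one that reacts.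
- Fallback (known chemistry): it sets out from 10 and comes back at 11, which closes to 12. The C2 hydroxyl of 10 is silylated (Et3SiCl, imidazole) to the triethylsilyl ether F1. Hydroboration with 9-borabicyclo[3.3.1]nonane (THF, 65 °C) adds H to C3 and boron to C4 syn, on the face anti to ring A in the same strain-controlled conformer, giving the B-alkyl borane F2. Carbonylation of F2 under CO (1 atm) with LiAlH(OtBu)3, followed by buffered H2O2, inserts one carbon with retention and gives the silyl-protected aldehyde F3. Buffered HF·pyridine then removes the triethylsilyl group to give 11.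

**Step 8.**
- Likely failure: insufficient enantioselection in the addition of an α-branched alkenylchromium to an aromatic aldehyde, and reductive pinacol dimerisation of the aldehyde.
- Fallback: it sets out from 9 and 2 and comes back at 10. A non-asymmetric coupling (CrCl2 in excess, NiCl2 1 mol%, DMF) gives the racemic alcohol F4. Esterification with (S)-O-methylmandelic acid (DCC, DMAP) gives diastereomeric esters that are separated by chromatography. The ester of the S carbinol, F5, is cleaved with iBu2AlH at −78 °C to 10.

**Step 10.**
- Likely failure: ionisation of the benzylic C2–O1 bond by the Lewis acid, leading to epimerisation at C2, reductive ring opening or attack of ring B on C2; partial loss of the C9 silyl ether.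
- Fallback: it sets out from 12 and comes back at 13 without any acid. NaBH4 reduces the lactol to the 1,4-diol F6. TsCl with pyridine and DMAP sulfonylates the primary C5 hydroxyl selectively to tosylate F7. F7 closes on warming in pyridine by 5-exo-tet attack of the C2 hydroxyl on C5, with C2 untouched.

**Step 11.**
- Likely failure: the acid also opens or epimerises the benzylic ether, or begins to remove aryl silyl ethers before the C9 ether is gone.
- Fallback: it sets out from 13 and comes back at 19. Bu4NF/AcOH removes all three silyl groups to give the free triol F8. A Mitsunobu esterification (PPh3, diisopropyl azodicarboxylate, THF, 0 °C) with acid 17 activates only the primary C9 hydroxyl, and the carboxylate, far more acidic than the phenols, is the nucleophile; this gives ester F9. Bu4NF/AcOH then gives 19.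

## Further compounds

F1 | step 9 | C2 O-triethylsilyl ether of 10 | CC[Si](CC)(CC)O[C@@H](c1ccc(O[Si](C)(C)C(C)(C)C)c(OC)c1)/C(CO[Si](C)(C)C(C)(C)C)=C\Cc1ccc(O[Si](C)(C)C(C)(C)C)c(OC)c1
F2 | step 9 | B-alkyl-9-borabicyclo[3.3.1]nonane with boron on C4 and H on C3 (syn) | C1CC2CCCC(C1)B2[C@@H](Cc1ccc(O[Si](C)(C)C(C)(C)C)c(OC)c1)[C@@H](CO[Si](C)(C)C(C)(C)C)[C@@H](O[Si](CC)(CC)CC)c1ccc(O[Si](C)(C)C(C)(C)C)c(OC)c1
F3 | step 9 | C2 O-triethylsilyl ether of aldehyde 11 | O=C[C@@H](Cc1ccc(O[Si](C)(C)C(C)(C)C)c(OC)c1)[C@@H](CO[Si](C)(C)C(C)(C)C)[C@@H](O[Si](CC)(CC)CC)c1ccc(O[Si](C)(C)C(C)(C)C)c(OC)c1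
F4 | step 8 | racemic (Z)-allylic alcohol corresponding to 10 | OC(c1ccc(O[Si](C)(C)C(C)(C)C)c(OC)c1)/C(CO[Si](C)(C)C(C)(C)C)=C\Cc1ccc(O[Si](C)(C)C(C)(C)C)c(OC)c1
F5 | step 8 | (S)-O-methylmandelate of 10 | CO[C@H](C(=O)O[C@@H](c1ccc(O[Si](C)(C)C(C)(C)C)c(OC)c1)/C(CO[Si](C)(C)C(C)(C)C)=C\Cc1ccc(O[Si](C)(C)C(C)(C)C)c(OC)c1)c1ccccc1
F6 | step 10 | 1,4-diol from reduction of 12 (C2 hydroxyl and C5 hydroxyl) | OC[C@@H](Cc1ccc(O[Si](C)(C)C(C)(C)C)c(OC)c1)[C@@H](CO[Si](C)(C)C(C)(C)C)[C@@H](O)c1ccc(O[Si](C)(C)C(C)(C)C)c(OC)c1
F7 | step 10 | primary C5 p-toluenesulfonate of F6 | Cc1ccc(cc1)S(=O)(=O)OC[C@@H](Cc1ccc(O[Si](C)(C)C(C)(C)C)c(OC)c1)[C@@H](CO[Si](C)(C)C(C)(C)C)[C@@H](O)c1ccc(O[Si](C)(C)C(C)(C)C)c(OC)c1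
F8 | step 11 | [(2R,3S,4S)-2-(4-hydroxy-3-methoxyphenyl)-4-(4-hydroxy-3-methoxybenzyl)oxolan-3-yl]methanol | COc1cc(C[C@@H]2CO[C@@H](c3ccc(O)c(OC)c3)[C@@H]2CO)ccc1O
F9 | step 11 | C9 ester of F8 with acid 17 (guaiacyl phenols free) | COc1cc(C[C@@H]2CO[C@@H](c3ccc(O)c(OC)c3)[C@@H]2COC(=O)/C=C/c2ccc(O[Si](C)(C)C(C)(C)C)c(O[Si](C)(C)C(C)(C)C)c2)ccc1O
A1 | alternative 1 | (5S)-5-[(1S,2R,5S)-2-isopropyl-5-methylcyclohexyloxy]furan-2(5H)-one | O=C1O[C@H](O[C@H]2C[C@@H](C)CC[C@@H]2C(C)C)C=C1
A2 | alternative 1 | 2-[4-(TBS-oxy)-3-methoxyphenyl]-1,3-dithiane | COc1cc(C2SCCCS2)ccc1O[Si](C)(C)C(C)(C)C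
A3 | alternative 1 | trans,trans lactone carrying the menthyloxy acetal, the 2-aryl-1,3-dithian-2-yl group and the aryl(hydroxy)methyl group (one carbinol epimer) | O=C1O[C@H](O[C@H]2C[C@@H](C)CC[C@@H]2C(C)C)[C@@H](C2(c3ccc(O[Si](C)(C)C(C)(C)C)c(OC)c3)SCCCS2)[C@@H]1[C@@H](O)c1ccc(O[Si](C)(C)C(C)(C)C)c(OC)c1
A4 | alternative 2 | methyl 3-{[(methoxycarbonyl)oxy]methyl}but-3-enoate | C=C(COC(=O)OC)CC(=O)OC
A5 | alternative 2 | methyl trans-2-[4-(TBS-oxy)-3-methoxyphenyl]-4-methyleneoxolane-3-carboxylate | C=C1CO[C@@H](c2ccc(O[Si](C)(C)C(C)(C)C)c(OC)c2)[C@@H]1C(=O)OC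
A6 | alternative 3 | (E)-cinnamyl ether of the aryl(oxiranyl)methanol, C2 as in the target, epoxide carbon of either configuration | COc1cc(/C=C/CO[C@@H](c2ccc(O[Si](C)(C)C(C)(C)C)c(OC)c2)C2CO2)ccc1O[Si](C)(C)C(C)(C)C
A7 | alternative 3 | bis-silyl oxolane with free C9 hydroxyl, identical with 14 | COc1cc(C[C@@H]2CO[C@@H](c3ccc(O[Si](C)(C)C(C)(C)C)c(OC)c3)[C@@H]2CO)ccc1O[Si](C)(C)C(C)(C)C
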